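**Retrosynthetic overview**

1. Target 6 ⇒ ortho-quinone methide 5 (retro oxa-6π electrocyclization) ⇒ 3,5-diprenyl-2,4,6-trihydroxybenzophenone 4 (retro dehydrogenation). The pyran ring comes from one C-prenyl group and the free 4-OH, with no protecting groups.
2. 4 ⇒ 2,4,6-trihydroxybenzophenone 1 + two prenyl bromide 2 (double aromatic C-prenylation in water; both C5 units go in together).
3. Ring order: the phenyl and phloroglucinol rings are bought as 1. The 2H-pyran ring is the only ring made and is closed last, mirroring the biosynthetic order (acylphloroglucinol, then prenylation, then oxidative pyran closure).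

Assumption: the target has no stereocentre or stereogenic double bond, so there is no configuration to set; 1 (CAS 3555-86-0) and 2 are taken as catalogue chemicals (prenyl = 3-methylbut-2-en-1-yl).

**Route**

Step 1
Reactants: 1 2,4,6-trihydroxybenzophenone; 2 prenyl bromide (1-bromo-3-methylbut-2-ene)
Product: 4 3,5-diprenyl-2,4,6-trihydroxybenzophenone, via 3-prenyl-2,4,6-trihydroxybenzophenone 3 (not isolated)
Conditions: 2 (2.1 equiv, slow addition), 5% aq KOH (3 equiv), 0 °C, 3 h; then cold 1 M HCl
Reagents that add atoms: prenyl bromide (compound 2), CC(C)=CCBr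
Why: Phenolate C-alkylation in water (the laboratory counterpart of aromatic prenyl transfer) goes to carbon because hydrogen bonding shields the phenolate oxygens and C3/C5 are the only nucleophilic ring carbons, and two equivalents of 2 at 0 °C stop at the 3,5-dialkylated stage before geminal, dearomatizing prenylation takes over; no stereocenter is formed.

Step 2
Reactants: 4 3,5-diprenyl-2,4,6-trihydroxybenzophenone
Product: 6 [5,7-dihydroxy-2,2-dimethyl-8-(3-methylbut-2-en-1-yl)-2H-chromen-6-yl](phenyl)methanone (target), via ortho-quinone methide 5 (not isolated)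
Conditions: DDQ (1.0 equiv, added in portions), dry PhMe, 0 °C to rt, 2 h; filter off the hydroquinone
Reagents that add atoms: none
Why: DDQ dehydrogenation (hydride abstraction from the benzylic-allylic CH2 of one prenyl group on a ring activated by three oxygens) gives ortho-quinone methide 5 with its carbonyl at the non-chelated, most acidic 4-oxygen, and 5 closes by oxa-6π electrocyclization to the 2H-pyran; both prenyl groups flank O-4, so either gives the same product, closure onto a 2- or 6-OH would have to break its hydrogen bond to the benzoyl carbonyl, and after one closure the remaining prenyl group has only such a chelated OH beside it, which slows a second cyclization; no stereocenter is formed.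

**Compound list**

1 | 2,4,6-trihydroxybenzophenone, phenyl(2,4,6-trihydroxyphenyl)methanone | O=C(c1ccccc1)c1c(O)cc(O)cc1O | starting material
2 | prenyl bromide, 1-bromo-3-methylbut-2-ene | CC(C)=CCBr | starting material
3 | 3-prenyl-2,4,6-trihydroxybenzophenone, [2,4,6-trihydroxy-3-(3-methylbut-2-en-1-yl)phenyl](phenyl)methanone | CC(C)=CCc1c(O)cc(O)c(C(=O)c2ccccc2)c1O | intermediate
4 | 3,5-diprenyl-2,4,6-trihydroxybenzophenone, [2,4,6-trihydroxy-3,5-bis(3-methylbut-2-en-1-yl)phenyl](phenyl)methanone | CC(C)=CCc1c(O)c(CC=C(C)C)c(O)c(C(=O)c2ccccc2)c1O | intermediate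
5 | ortho-quinone methide, (6Z)-4-benzoyl-3,5-dihydroxy-2-(3-methylbut-2-en-1-yl)-6-(3-methylbut-2-en-1-ylidene)cyclohexa-2,4-dien-1-one | CC(C)=C/C=C1\C(=O)C(CC=C(C)C)=C(O)C(C(=O)c2ccccc2)=C1O | intermediate
6 | [5,7-dihydroxy-2,2-dimethyl-8-(3-methylbut-2-en-1-yl)-2H-chromen-6-yl](phenyl)methanone (achiral) | CC(C)=CCc1c(O)c(C(=O)c2ccccc2)c(O)c2c1OC(C)(C)C=C2 | target

**Totals**

Total step count: 2. Longest linear sequence: 2 steps.

**Steps most likely to fail**

The route has only two steps, so both are ranked, the riskier first.

Step 2 (dehydrogenative pyran closure). Three things can go wrong: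
- Closure onto a chelated 2- or 6-OH would give the isomeric 8-benzoyl-6-prenyl chromene.
- A second dehydrogenation of the remaining prenyl group would give a bis-pyran.
- DDQ may simply oxidise the free triphenol.

The fallback fixes the pyran oxygen by construction and sets out from 1. Alkylation of the most acidic, non-chelated 4-OH with 3-chloro-3-methylbut-1-yne (K2CO3, KI, acetone, reflux) gives the aryl propargyl ether [2,6-dihydroxy-4-(2-methylbut-3-yn-2-yloxy)phenyl](phenyl)methanone F1. Heating F1 (xylene, 140 °C) brings about propargyl Claisen rearrangement, 1,5-hydrogen shift and oxa-6π electrocyclization to (5,7-dihydroxy-2,2-dimethyl-2H-chromen-6-yl)(phenyl)methanone F2. C-prenylation of F2 at C8, its only free ring carbon, with 2 (aq KOH, 0 °C) comes back to the route at 6.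

Step 1 (double C-prenylation). A statistical mixture is expected: mono-adduct 3, geminal and triple alkylation products, and O-prenyl ethers. The yield of 4 is likely to be moderate (roughly 40%), with recovered 3 resubmitted.

The fallback separates alkylation from C–C bond formation and sets out from 1. O-alkylation with 2 (2.2 equiv, K2CO3, acetone, reflux) gives the bis-ether [2-hydroxy-4,6-bis(3-methylbut-2-en-1-yloxy)phenyl](phenyl)methanone F3. Bi(OTf)3 (5 mol%, CH2Cl2, 0 °C) then induces 1,3 O-to-C prenyl shifts. Because C3 and C5 are the only free ring positions, both groups can only end up there, and the fallback comes back to the route at 4.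

**Further compounds**

F1 | step 2 | [2,6-dihydroxy-4-(2-methylbut-3-yn-2-yloxy)phenyl](phenyl)methanone | C#CC(C)(C)Oc1cc(O)c(C(=O)c2ccccc2)c(O)c1
F2 | step 2 | (5,7-dihydroxy-2,2-dimethyl-2H-chromen-6-yl)(phenyl)methanone | CC1(C)C=Cc2c(O1)cc(O)c(C(=O)c3ccccc3)c2O
F3 | step 1 | [2-hydroxy-4,6-bis(3-methylbut-2-en-1-yloxy)phenyl](phenyl)methanone | CC(C)=CCOc1cc(OCC=C(C)C)c(C(=O)c2ccccc2)c(O)c1
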